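**Plan**
Retrosynthetic cuts, in order: the C6–O acyl bond; the C13–OH/C14=C15 unit, traced back through a C15–I bond to the two C–O bonds of a C13–C14 oxirane; the C13=C14 bond (olefination); the C8–O/C17–H pair (spiro-oxirane on the 8(17)-methylene); and last the native C13–C14 bond of a larch labdane.
Enabling feature: C13 is an acyclic tertiary carbinol bearing the C14=C15 vinyl group, so O–C13–C14=C15 is the retron of a 2,3-epoxy alcohol (oxirane on C13/C14, OH on C15). At that stage the side chain on C9 of the A/B trans-decalin holds the only C=C bond of the molecule.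
Forward order: rings A and B are bought intact. The side chain is shortened to a C13 ketone and regrown by C14–C15 as an E-enoate. The C8/C17 oxirane is closed and opened by hydride, the C13/C14 oxirane is closed in the key step and opened by zinc, and the ester is attached last.
Stereochemistry: C5, C6, C9 and C10 come from larixyl acetate 1. C8 comes from α-face epoxidation, the β face being blocked by the axial methyl on C10. C13 comes from the (S,S)-tartrate ligand of the titanium epoxidation acting on a geometrically pure E-alkene. The Z geometry of the ester is bought with the acid.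

Key step: step 5

Remark: labdane numbering is used (C1–C10 decalin, C11–C16 side chain, C17 on C8, C18/C19 on C4, C20 on C10), and every compound belongs to the normal series (5α-H, 9α-H, 10β-CH3). Larixyl acetate is taken as a purchasable larch-resin natural product.

Step 1
Reactants: 1 larixyl acetate, (13S)-6α-acetoxylabda-8(17),14-dien-13-ol
Product: 2 6α-acetoxy-14,15-dinorlabd-8(17)-en-13-one
Conditions: KMnO4, BnEt3NCl (cat.), CH2Cl2, 0 °C → rt
Reagents that add atoms: none
Why: Permanganate degradation of a tertiary vinyl carbinol (dihydroxylation, glycol cleavage, oxidative decarboxylation), the classical side-chain shortening of 8(17),14-labdadien-13-ols, removes C14 and C15 and leaves the C13 oxygen as the ketone, while the hindered 8(17)-methylene reacts more slowly and the acetate shields the C6 oxygen; no stereocentre is formed and the unwanted 13S centre disappears.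

Step 2
Reactants: 2 6α-acetoxy-14,15-dinorlabd-8(17)-en-13-one; 3 triethyl phosphonoacetate
Product: 4 ethyl (13E)-6α-acetoxylabda-8(17),13-dien-15-oate
Conditions: NaH, THF, 0 → 50 °C; Z isomer removed by chromatography
Reagents that add atoms: triethyl phosphonoacetate (3), CCOC(=O)CP(=O)(OCC)OCC
Why: Horner–Wadsworth–Emmons olefination of a methyl ketone forms C13=C14 under reversible-addition control with the ester trans to the larger C12 chain, so the E ester should predominate, and the Z ester is separated here because alkene geometry is translated into C13 configuration in step 5.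

Step 3
Reactants: 4 ethyl (13E)-6α-acetoxylabda-8(17),13-dien-15-oate
Product: 5 ethyl (13E)-6α-acetoxy-8α,17-epoxylabd-13-en-15-oate
Conditions: mCPBA, CH2Cl2, 0 °C
Reagents that add atoms: mCPBA, O=C(OO)c1cccc(Cl)c1
Why: Prilezhaev epoxidation is chemoselective for the electron-rich 1,1-disubstituted 8(17)-alkene over the ester-deactivated C13=C14 bond, and the axial C20 methyl on C10 blocks the β face, so oxygen should arrive from the α face and set C8 with an equatorial 8α C–O bond.

Step 4
Reactants: 5 ethyl (13E)-6α-acetoxy-8α,17-epoxylabd-13-en-15-oate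
Product: 6 (13E)-labd-13-ene-6α,8α,15-triol
Conditions: LiAlH4, THF, 0 °C → reflux
Reagents that add atoms: none
Why: Global LiAlH4 reduction gives the E-allylic alcohol by 1,2-reduction of the β,β-disubstituted enoate, cleaves the acetate, and opens the spiro-oxirane by SN2 attack of hydride at the unhindered C17 methylene, so the C8–O bond is untouched and the 8α-carbinol keeps the configuration set in step 3.

Step 5
Reactants: 6 (13E)-labd-13-ene-6α,8α,15-triol; 7 D-(−)-diethyl tartrate (chiral ligand, not incorporated)
Product: 8 (13R,14R)-13,14-epoxylabdane-6α,8α,15-triol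
Conditions: Ti(OiPr)4 (1 equiv), 7 (1.2 equiv), t-BuOOH (decane), 4 Å MS, CH2Cl2, −25 °C; non-acidic work-up
Reagents that add atoms: tert-butyl hydroperoxide, CC(C)(C)OO
Why: This is a Katsuki–Sharpless asymmetric epoxidation: the C15 alkoxide and tert-butyl peroxide exchange onto the dimeric titanium–tartrate complex, and the activated peroxide oxygen passes in one concerted suprafacial event to C13=C14. The oxirane (O, C13, C14) is the only ring made; it closes by syn transfer of a single oxygen atom to both alkene carbons ([2+1] addition), so the E geometry appears as the trans relation of C12 and C15 on the ring. C13 and C14 are both fixed by the (S,S)-tartrate, which for an E-allylic alcohol of the geraniol type delivers oxygen to the face giving the (R,R)-epoxide, as geraniol gives (2R,3R)-epoxygeraniol, while the nearest ring stereocentre C9 lies three bonds from C13 and should add no meaningful bias. The step needs face selectivity and geometric purity, which are secured by the primary allylic C15–OH as the only good titanium anchor next to the only C=C bond of 6 and by removal of the Z ester in step 2. The hindered 6α- and tertiary 8α-hydroxyls have no alkene within reach, a full equivalent of titanium–tartrate absorbs their reversible binding, and the low temperature and non-acidic work-up keep the 8α-hydroxyl from attacking the oxirane at C13.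

Step 6
Reactants: 8 (13R,14R)-13,14-epoxylabdane-6α,8α,15-triol
Product: 9 (13R,14S)-13,14-epoxy-15-iodolabdane-6α,8α-diol
Conditions: PPh3, I2, imidazole, THF, 0 °C, dark
Reagents that add atoms: iodine, II
Why: Appel-type (Garegg–Samuelsson) iodination proceeds through an alkoxyphosphonium salt that iodide can displace by SN2 only at the primary C15, the neopentyl-like 6α-OH and the tertiary 8α-OH being undisplaceable, while imidazole keeps the medium non-acidic so the oxirane survives and C13/C14 are untouched (the 14S label is only a CIP priority change).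

Step 7
Reactants: 9 (13R,14S)-13,14-epoxy-15-iodolabdane-6α,8α-diol
Product: 10 (13R)-labd-14-ene-6α,8α,13-triol
Conditions: Zn dust (activated), EtOH, reflux
Reagents that add atoms: none
Why: Zinc inserts into the C15–I bond and the organozinc undergoes β-elimination (reductive opening of a 2,3-epoxy iodide, as in the epoxygeraniol-to-linalool conversion), which breaks C14–O and forms C14=C15 while the C13–O bond is never broken, so the 13R configuration is carried over unchanged.

Step 8
Reactants: 10 (13R)-labd-14-ene-6α,8α,13-triol; 11 angelic acid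
Product: 13 (13R)-6α-angeloyloxylabd-14-ene-8α,13-diol (target), via angelic 2,4,6-trichlorobenzoic anhydride 12 (not isolated)
Conditions: 11, 2,4,6-Cl3C6H2COCl, Et3N, PhMe, rt; then 10, 80 °C, no DMAP
Reagents that add atoms: angelic acid (11), C/C=C(/C)C(=O)O; 2,4,6-trichlorobenzoyl chloride, O=C(Cl)c1c(Cl)cc(Cl)cc1Cl (atoms in 12 only)
Why: In this Yamaguchi-type mixed-anhydride esterification the alcohol attacks the less hindered angeloyl carbonyl of 12, only the secondary equatorial 6α-OH is acylated because the two tertiary carbinols are inert without a nucleophilic catalyst, and leaving out DMAP avoids the addition–elimination pathway that isomerises angelates, so the Z geometry of 11 is retained.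

**Compound list**
1 | larixyl acetate, (13S)-6α-acetoxylabda-8(17),14-dien-13-ol | C=C[C@@](C)(O)CC[C@@H]1[C@@]2(C)CCCC(C)(C)[C@@H]2[C@@H](OC(C)=O)CC1=C | starting material
2 | 6α-acetoxy-14,15-dinorlabd-8(17)-en-13-one | CC(=O)CC[C@@H]1[C@@]2(C)CCCC(C)(C)[C@@H]2[C@@H](OC(C)=O)CC1=C | intermediate
3 | triethyl phosphonoacetate | CCOC(=O)CP(=O)(OCC)OCC | starting material
4 | ethyl (13E)-6α-acetoxylabda-8(17),13-dien-15-oate | CCOC(=O)/C=C(\C)CC[C@@H]1[C@@]2(C)CCCC(C)(C)[C@@H]2[C@@H](OC(C)=O)CC1=C | intermediate
5 | ethyl (13E)-6α-acetoxy-8α,17-epoxylabd-13-en-15-oate | CCOC(=O)/C=C(\C)CC[C@@H]1[C@@]2(C)CCCC(C)(C)[C@@H]2[C@@H](OC(C)=O)C[C@@]13OC3 | intermediate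
6 | (13E)-labd-13-ene-6α,8α,15-triol | OC/C=C(\C)CC[C@@H]1[C@@]2(C)CCCC(C)(C)[C@@H]2[C@@H](O)C[C@@]1(C)O | intermediate
7 | D-(−)-diethyl tartrate, diethyl (2S,3S)-tartrate | CCOC(=O)[C@@H](O)[C@H](O)C(=O)OCC | starting material
8 | (13R,14R)-13,14-epoxylabdane-6α,8α,15-triol | OC[C@H]1O[C@]1(C)CC[C@@H]2[C@@]3(C)CCCC(C)(C)[C@@H]3[C@@H](O)C[C@@]2(C)O | intermediate
9 | (13R,14S)-13,14-epoxy-15-iodolabdane-6α,8α-diol | IC[C@H]1O[C@]1(C)CC[C@@H]2[C@@]3(C)CCCC(C)(C)[C@@H]3[C@@H](O)C[C@@]2(C)O | intermediate
10 | (13R)-labd-14-ene-6α,8α,13-triol | C=C[C@](C)(O)CC[C@@H]1[C@@]2(C)CCCC(C)(C)[C@@H]2[C@@H](O)C[C@@]1(C)O | intermediate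
11 | angelic acid, (Z)-2-methylbut-2-enoic acid | C/C=C(/C)C(=O)O | starting material
12 | angelic 2,4,6-trichlorobenzoic anhydride | C/C=C(/C)C(=O)OC(=O)c1c(Cl)cc(Cl)cc1Cl | intermediate
13 | (13R)-6α-angeloyloxylabd-14-ene-8α,13-diol | C=C[C@](C)(O)CC[C@@H]1[C@@]2(C)CCCC(C)(C)[C@@H]2[C@@H](OC(=O)/C(C)=C\C)C[C@@]1(C)O | target

Total step count: 8. Longest linear sequence: 8 steps (1 → 13).

**Steps most likely to fail**

Step 5. Binding of the 6α- and 8α-hydroxyls to titanium may erode face selectivity. Titanium-assisted 6-exo attack of the 8α-hydroxyl on C13 of the fresh oxirane may also consume the product and invert C13. The fallback sets out from 4 and returns at 10; it sets C13 before any C8 hydroxyl exists.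
- DIBAL-H (CH2Cl2, −78 → 0 °C) reduces the ester and removes the acetate to give (13E)-labda-8(17),13-diene-6α,15-diol F1.
- The same titanium/D-(−)-tartrate epoxidation, which leaves the isolated 8(17)-alkene alone, should give (13R,14R)-13,14-epoxylabd-8(17)-ene-6α,15-diol F2.
- PPh3/I2/imidazole gives (13R,14S)-13,14-epoxy-15-iodolabd-8(17)-en-6α-ol F3.
- Zinc in ethanol gives (13R)-labda-8(17),14-diene-6α,13-diol F4.
- mCPBA attacks the 1,1-disubstituted alkene in preference to the monosubstituted vinyl group, from the α face, to give (13R)-8α,17-epoxylabd-14-ene-6α,13-diol F5.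
- LiAlH4 opens this oxirane at C17 to give 10.

Step 8. Acylation of the hindered 6α-hydroxyl may be slow, and forcing conditions invite Z-to-E isomerisation of the activated acyl unit or ionisation of the tertiary allylic carbinol. The fallback sets out from 10 and returns at 13; it builds the Z-alkene after the ester bond.
- EDC/DMAP coupling of 10 with 2-[bis(2,2,2-trifluoroethoxy)phosphoryl]propanoic acid acylates only the secondary hydroxyl. It gives (13R)-6α-{2-[bis(2,2,2-trifluoroethoxy)phosphoryl]propanoyloxy}labd-14-ene-8α,13-diol F6, epimeric at the phosphonate carbon, which becomes sp2.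
- Still–Gennari olefination (KHMDS, 18-crown-6, THF, −78 °C, acetaldehyde) should then close the Z-trisubstituted alkene of 13. The phosphonate C–H is far more acidic than the tertiary hydroxyls.

Step 2. The methyl and CH2 groups on C13 are poorly differentiated, so E/Z selectivity may be modest and much material could be lost on separation. The fallback sets out from 2 and returns at 10; it uses both geometric isomers convergently instead of relying on selectivity.
- The olefination of 2 delivers, beside 4, ethyl (13Z)-6α-acetoxylabda-8(17),13-dien-15-oate F7, which is collected.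
- mCPBA gives ethyl (13Z)-6α-acetoxy-8α,17-epoxylabd-13-en-15-oate F8.
- LiAlH4 gives (13Z)-labd-13-ene-6α,8α,15-triol F9.
- Titanium epoxidation with purchased L-(+)-diethyl tartrate, which on a nerol-type Z-alkene places oxygen on the face that again makes C13 R, should give (13R,14S)-13,14-epoxylabdane-6α,8α,15-triol F10.
- Iodination gives (13R,14R)-13,14-epoxy-15-iodolabdane-6α,8α-diol F11.
- Zinc destroys C14 as a stereocentre and gives the same 10.

**Further compounds**
F1 | step 5 | (13E)-labda-8(17),13-diene-6α,15-diol | OC/C=C(\C)CC[C@@H]1[C@@]2(C)CCCC(C)(C)[C@@H]2[C@@H](O)CC1=C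
F2 | step 5 | (13R,14R)-13,14-epoxylabd-8(17)-ene-6α,15-diol | OC[C@H]1O[C@]1(C)CC[C@@H]2[C@@]3(C)CCCC(C)(C)[C@@H]3[C@@H](O)CC2=C
F3 | step 5 | (13R,14S)-13,14-epoxy-15-iodolabd-8(17)-en-6α-ol | IC[C@H]1O[C@]1(C)CC[C@@H]2[C@@]3(C)CCCC(C)(C)[C@@H]3[C@@H](O)CC2=C
F4 | step 5 | (13R)-labda-8(17),14-diene-6α,13-diol | C=C[C@](C)(O)CC[C@@H]1[C@@]2(C)CCCC(C)(C)[C@@H]2[C@@H](O)CC1=C
F5 | step 5 | (13R)-8α,17-epoxylabd-14-ene-6α,13-diol | C=C[C@](C)(O)CC[C@@H]1[C@@]2(C)CCCC(C)(C)[C@@H]2[C@@H](O)C[C@@]13OC3
F6 | step 8 | (13R)-6α-{2-[bis(2,2,2-trifluoroethoxy)phosphoryl]propanoyloxy}labd-14-ene-8α,13-diol | C=C[C@](C)(O)CC[C@@H]1[C@@]2(C)CCCC(C)(C)[C@@H]2[C@@H](OC(=O)C(C)P(=O)(OCC(F)(F)F)OCC(F)(F)F)C[C@@]1(C)O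
F7 | step 2 | ethyl (13Z)-6α-acetoxylabda-8(17),13-dien-15-oate | CCOC(=O)/C=C(/C)CC[C@@H]1[C@@]2(C)CCCC(C)(C)[C@@H]2[C@@H](OC(C)=O)CC1=C
F8 | step 2 | ethyl (13Z)-6α-acetoxy-8α,17-epoxylabd-13-en-15-oate | CCOC(=O)/C=C(/C)CC[C@@H]1[C@@]2(C)CCCC(C)(C)[C@@H]2[C@@H](OC(C)=O)C[C@@]13OC3
F9 | step 2 | (13Z)-labd-13-ene-6α,8α,15-triol | OC/C=C(/C)CC[C@@H]1[C@@]2(C)CCCC(C)(C)[C@@H]2[C@@H](O)C[C@@]1(C)O
F10 | step 2 | (13R,14S)-13,14-epoxylabdane-6α,8α,15-triol | OC[C@@H]1O[C@]1(C)CC[C@@H]2[C@@]3(C)CCCC(C)(C)[C@@H]3[C@@H](O)C[C@@]2(C)O
F11 | step 2 | (13R,14R)-13,14-epoxy-15-iodolabdane-6α,8α-diol | IC[C@@H]1O[C@]1(C)CC[C@@H]2[C@@]3(C)CCCC(C)(C)[C@@H]3[C@@H](O)C[C@@]2(C)O
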